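The trap at this bench was to expect more Q to raise E as a percent of the Q charged. The winter run was charged with 4.00 times the Q of the midnight run, yet its highest reading, in percent of the Q charged, was 9.9% against 10.9%.

| flask | Q | X | J | remark | time |
|---|---|---|---|---|---|
| midnight | 0.50 M | 0.60 M | 80 mM | run made earlier |  |
| winter | 2 M | 0.60 M | 80 mM | run made earlier |  |
| noon | 1 M | 1.2 M | 80 mM | run made earlier |  |
| flask | 1.0 M | 0.600 M | 80 mM |  | 15 d |

| run | time / d | E / % |
|---|---|---|
| midnight | 0.250 | 6.5 |
| midnight | 0.625 | 10.9 |
| midnight | 1.04 | 9.6 |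
| midnight | 2.50 | 10.4 |
| midnight | 5.00 | 9.2 |
| midnight | 10.0 | 6.0 |
| winter | 0.250 | 5.5 |
| winter | 0.625 | 9.9 |
| winter | 1.04 | 6.0 |
| winter | 2.50 | 6.1 |
| winter | 5.00 | 7.2 |
| winter | 10.0 | 4.5 |
| noon | 0.250 | 15.8 |
| noon | 0.625 | 17.0 |
| noon | 1.67 | 18.3 |
| noon | 4.00 | 15.6 |
| noon | 10.0 | 11.3 |

(readings scatter by 1 percentage point)

- the earlier runs were read with a standard deviation of 1 percentage point

* when, up to 15 d, the flask holds most E
* the amount of E, in percent of the Q charged, at that time
* earliest time at which at least nineteen twentieths of that best amount are there, in d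
* latest time at which they still are, in d

I left you the flask with Q, X and J charged as listed, X being the limiting reagent. I treated Q as staying near its charge and reckoned only the small part of it taken into E, a part I expected to follow the X charge. The highest reading divided by the X charge averaged 0.166 M⁻¹ over the earlier runs; I called this the take. Run by run it went from 0.153 M⁻¹ at noon to 0.182 M⁻¹ at midnight, on readings scattered by 1 point.

So I expected your flask to reach 9.98% of the Q charged. The highest readings of the earlier runs stood between 0.625 d and 1.67 d. The forecast gave 9.4% at 0.9 d, with a window from 0.5 d to 2 d, on the view that the runs “rise within about a day, then fade slowly”; my figure was above it. I asked you to add no Q and to take the flask inside that window.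

The flask gave 10.3% at 1.15 d, and the window asked for ran from 0.651 d to 2.33 d.

    Q + X + J ⇌ E + J, rate k1*[Q]*[X]*[J] forward; the back reaction follows from the equilibrium constant (K = 5.20 M⁻¹, k = 0.370 M⁻² h⁻¹)
    E ⇌ Z (K = 0.640, k = 0.0550 h⁻¹)
    X → G (k = 0.0600 h⁻¹)

At 1.15 d the flask still held 84.2% of its Q and 10.3% of its X. Its own take was 0.172 M⁻¹. The neighbour flask with 1.5 M of X had a reckoned peak of 24.9% from the take, and it reached 23.1%.

The readings are calculated from invented constants; the scatter is artificial.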